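**Plan**
Retrosynthesis: the ferulate ester C–O bond is cut first and the C3=C4 double bond is returned to a chroman. Ring A is then opened at C5–C6 (chromene numbering). This is possible because the acetyl at C6, the hydroxyl at C7 and the ring oxygen at C8a sit on alternate carbons as in a β-polycarbonyl chain, with C5 as a formyl carbon and the enol ether C8a=C4a of a dihydropyran standing in for the third carbonyl.
Further cuts: C7–C8 (acylation at the methyl group of a formyl-methyl-dihydropyran), C4a–C5 (formylation), O1–C8a (cyclodehydration) and C3–C4 (epoxide opening).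
Forward: the chain is joined by Grignard opening of silylated 2-methylglycidol and the pyran ring is closed first. The formyl carbon and the masked diketone arm are then added, ring A is closed by Knoevenagel condensation and aromatisation, the chroman is dehydrogenated and the ferulate is attached last.
Stereochemistry: the only stereocentre, C2 (R), is the quaternary carbon of (S)-2-methylglycidol; none of its four bonds is broken at any stage.

Key step: step 9

Assumption: the ethylene ketal of ethyl acetoacetate is bought as such, and the primary alcohol is carried as a tert-butyldiphenylsilyl ether because it should resist the Vilsmeier reagent and the acidic steps better than a tert-butyldimethylsilyl ether.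

**Step 1**
Reactants: 1 (S)-2-methylglycidol, (2S)-(2-methyloxiran-2-yl)methanol
Product: 2 tert-butyl{[(2R)-2-methyloxiran-2-yl]methoxy}diphenylsilane
Conditions: TBDPSCl, imidazole, CH2Cl2, 0 °C to rt
Reagents that add atoms: tert-butyl(chloro)diphenylsilane, CC(C)(C)[Si](Cl)(c1ccccc1)c1ccccc1
Why: Imidazole-promoted silylation of a primary alcohol leaves the epoxide and its quaternary carbon untouched; the descriptor changes from S to R only because the silyloxymethyl arm now outranks the ring CH2.

**Step 2**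
Reactants: 2 tert-butyl{[(2R)-2-methyloxiran-2-yl]methoxy}diphenylsilane; 3 but-3-en-1-ylmagnesium bromide
Product: 4 (2R)-1-[(tert-butyldiphenylsilyl)oxy]-2-methylhept-6-en-2-ol
Conditions: CuI (10 mol %), THF, −30 to 0 °C; aq NH4Cl
Reagents that add atoms: none
Why: Copper-catalysed Grignard opening of a 2,2-disubstituted epoxide occurs by SN2 attack at the unsubstituted CH2, so the C–O bond of the quaternary carbon stays intact and the tertiary carbinol keeps the configuration of 1.

**Step 3**
Reactants: 4 (2R)-1-[(tert-butyldiphenylsilyl)oxy]-2-methylhept-6-en-2-ol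
Product: 5 (6R)-7-[(tert-butyldiphenylsilyl)oxy]-6-hydroxy-6-methylheptan-2-one
Conditions: PdCl2 (10 mol %), CuCl, O2 (1 atm), DMF/H2O, rt
Reagents that add atoms: water, O
Why: Tsuji–Wacker oxidation should turn the terminal alkene into the methyl ketone with Markovnikov selectivity, while the silyl ether and the tertiary alcohol are inert to the conditions.

**Step 4**
Reactants: 5 (6R)-7-[(tert-butyldiphenylsilyl)oxy]-6-hydroxy-6-methylheptan-2-one
Product: 7 tert-butyl{[(2R)-2,6-dimethyl-3,4-dihydro-2H-pyran-2-yl]methoxy}diphenylsilane, via cyclic hemiketal 6 (not isolated)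
Conditions: PPTS (cat.), toluene, reflux, Dean–Stark; Et3N quench
Reagents that add atoms: none
Why: Acid-catalysed cyclodehydration of a δ-hydroxy ketone (hemiketal formation, then loss of water through the oxocarbenium ion) should give the endocyclic trisubstituted enol ether, which is favoured over the exocyclic isomer under equilibrating conditions; the quaternary centre is not involved.

**Step 5**
Reactants: 7 tert-butyl{[(2R)-2,6-dimethyl-3,4-dihydro-2H-pyran-2-yl]methoxy}diphenylsilane
Product: 9 (2R)-2-{[(tert-butyldiphenylsilyl)oxy]methyl}-2,6-dimethyl-3,4-dihydro-2H-pyran-5-carbaldehyde, via iminium chloride 8 (not isolated)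
Conditions: POCl3 (1.1 equiv), DMF, CH2Cl2, 0 °C to rt; then aq NaOAc
Reagents that add atoms: N,N-dimethylformamide, CN(C)C=O; water, O
Why: Vilsmeier–Haack formylation attacks the nucleophilic β-carbon (C5) of the cyclic enol ether, and keeping the reagent near one equivalent at low temperature should avoid a second attack at the C6 methyl and spare the diphenylsilyl ether.

**Step 6**
Reactants: 10 ethyl (2-methyl-1,3-dioxolan-2-yl)acetate
Product: 11 N-methoxy-N-methyl-2-(2-methyl-1,3-dioxolan-2-yl)acetamide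
Conditions: MeNHOMe·HCl, i-PrMgCl, THF, −20 to 0 °C
Reagents that add atoms: N,O-dimethylhydroxylamine hydrochloride, Cl.CNOC
Why: Weinreb amide formation by aminolysis of the ester with the chloromagnesium amide of N,O-dimethylhydroxylamine is standard, and the dioxolane is stable to the basic medium.

**Step 7**
Reactants: 9 (2R)-2-{[(tert-butyldiphenylsilyl)oxy]methyl}-2,6-dimethyl-3,4-dihydro-2H-pyran-5-carbaldehyde; 11 N-methoxy-N-methyl-2-(2-methyl-1,3-dioxolan-2-yl)acetamide
Product: 14 (2R)-2-{[(tert-butyldiphenylsilyl)oxy]methyl}-2-methyl-6-[3-(2-methyl-1,3-dioxolan-2-yl)-2-oxopropyl]-3,4-dihydro-2H-pyran-5-carbaldehyde, via lithium dienolate 12 (not isolated), via tetrahedral lithium adduct 13 (not isolated)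
Conditions: lithium 2,2,6,6-tetramethylpiperidide (from the amine and n-BuLi), THF, −78 °C; then 11, −78 to 0 °C; aq NH4Cl
Reagents that add atoms: none
Why: Vinylogous Claisen acylation: the hindered amide base removes a proton from the C6 methyl (the formyl group has no α-hydrogen and C5 is fully substituted), and the dienolate attacks the Weinreb amide through its γ-carbon to give a chelated adduct that releases the ketone only on quench, as in γ-acylations of 6-methyl-1,3-dioxin-4-one dienolates.

**Step 8**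
Reactants: 14 (2R)-2-{[(tert-butyldiphenylsilyl)oxy]methyl}-2-methyl-6-[3-(2-methyl-1,3-dioxolan-2-yl)-2-oxopropyl]-3,4-dihydro-2H-pyran-5-carbaldehyde
Product: 15 (2R)-2-{[(tert-butyldiphenylsilyl)oxy]methyl}-6-(2,4-dioxopentyl)-2-methyl-3,4-dihydro-2H-pyran-5-carbaldehyde
Conditions: PPTS, acetone/H2O, 50 °C; used crude
Reagents that add atoms: water, O
Why: Acid-catalysed ketal hydrolysis unmasks the 1,3-diketone, and the vinylogous formate and the diphenylsilyl ether should tolerate pyridinium tosylate.

**Step 9**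
Reactants: 15 (2R)-2-{[(tert-butyldiphenylsilyl)oxy]methyl}-6-(2,4-dioxopentyl)-2-methyl-3,4-dihydro-2H-pyran-5-carbaldehyde
Product: 17 1-[(2R)-2-{[(tert-butyldiphenylsilyl)oxy]methyl}-7-hydroxy-2-methyl-3,4-dihydro-2H-chromen-6-yl]ethan-1-one, via cyclohexa-2,4-dienone 16 (not isolated)
Conditions: piperidine (20 mol %), AcOH (20 mol %), toluene, rt to 60 °C
Reagents that add atoms: none
Why: Proposed new method: piperidinium acetate enolises the 1,3-diketone (or turns the formyl group into its iminium ion), the doubly activated methylene carbon (future C6) adds to the formyl carbon (future C5), and loss of water gives dienone 16, whose C8 proton moves to oxygen to give the phenol irreversibly. The closest known reaction types are the intramolecular Knoevenagel or aldol aromatisation of poly-β-carbonyl chains to resorcinol-type arenes and the benzannulation of 3-formylchromones with 1,3-dicarbonyl compounds. Ring A closes in a 6-(enolendo)-exo-trig aldol mode and no stereocentre is created. The step needs C-attack by the central diketone carbon: the C8 methylene could only close a four-membered ring and the terminal methyl an eight-membered ring, and the hemiacetal from O-attack is reversible, so only the six-membered carbocycle can drain to the arene. Amine exchange at C8a and retro-Claisen cleavage should be limited by using the amine in catalytic, buffered amount, and the quaternary C2, which carries no hydrogen and whose C–O bond is never broken, cannot epimerise.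

**Step 10**
Reactants: 17 1-[(2R)-2-{[(tert-butyldiphenylsilyl)oxy]methyl}-7-hydroxy-2-methyl-3,4-dihydro-2H-chromen-6-yl]ethan-1-one
Product: 18 1-[(2R)-2-{[(tert-butyldiphenylsilyl)oxy]methyl}-7-hydroxy-2-methyl-2H-chromen-6-yl]ethan-1-one
Conditions: DDQ, 1,4-dioxane, reflux
Reagents that add atoms: none
Why: DDQ dehydrogenation of a chroman to a 2H-chromene proceeds by hydride abstraction from benzylic C4, assisted by the para 7-hydroxyl and the ortho ring oxygen, followed by loss of a C3 proton; C2 is quaternary and unaffected.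

**Step 11**
Reactants: 18 1-[(2R)-2-{[(tert-butyldiphenylsilyl)oxy]methyl}-7-hydroxy-2-methyl-2H-chromen-6-yl]ethan-1-one
Product: 19 1-[(2R)-7-hydroxy-2-(hydroxymethyl)-2-methyl-2H-chromen-6-yl]ethan-1-one
Conditions: Bu4NF (excess), THF, rt; aq NH4Cl
Reagents that add atoms: none
Why: Fluoride-mediated silyl ether cleavage should free the primary alcohol; the excess of fluoride allows for the acidic phenol, and the chromene and the ketone are inert.

**Step 12**
Reactants: 20 ferulic acid, (E)-3-(4-hydroxy-3-methoxyphenyl)prop-2-enoic acid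
Product: 21 (E)-3-(4-acetoxy-3-methoxyphenyl)prop-2-enoic acid
Conditions: Ac2O, pyridine, rt; then H2O
Reagents that add atoms: acetic anhydride, CC(=O)OC(C)=O
Why: Acetylation of the phenol (any mixed anhydride at the acid is hydrolysed on aqueous work-up) keeps the ferulic phenol from competing in the esterification.

**Step 13**
Reactants: 19 1-[(2R)-7-hydroxy-2-(hydroxymethyl)-2-methyl-2H-chromen-6-yl]ethan-1-one; 21 (E)-3-(4-acetoxy-3-methoxyphenyl)prop-2-enoic acid
Product: 22 [(2R)-6-acetyl-7-hydroxy-2-methyl-2H-chromen-2-yl]methyl (E)-3-(4-acetoxy-3-methoxyphenyl)prop-2-enoate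
Conditions: EDC·HCl, DMAP (cat.), CH2Cl2, 0 °C to rt
Reagents that add atoms: none
Why: Steglich esterification should acylate the primary alcohol in preference to the 7-hydroxyl, which is deactivated by its hydrogen bond to the ortho acetyl group, and it leaves the E-alkene geometry untouched.

**Step 14**
Reactants: 22 [(2R)-6-acetyl-7-hydroxy-2-methyl-2H-chromen-2-yl]methyl (E)-3-(4-acetoxy-3-methoxyphenyl)prop-2-enoate
Product: 23 [(2R)-6-acetyl-7-hydroxy-2-methyl-2H-chromen-2-yl]methyl (E)-3-(4-hydroxy-3-methoxyphenyl)prop-2-enoate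
Conditions: pyrrolidine, CH2Cl2, 0 °C
Reagents that add atoms: none
Why: Aminolysis of an aryl acetate by pyrrolidine is much faster than attack on the hindered alkyl cinnamate, so only the phenolic acetate should be removed (the same conditions would also clear any aryl ester formed at O7 in step 13).

**Compound list**
1 | (S)-2-methylglycidol, (2S)-(2-methyloxiran-2-yl)methanol | OC[C@@]1(C)CO1 | starting material
2 | tert-butyl{[(2R)-2-methyloxiran-2-yl]methoxy}diphenylsilane | CC(C)(C)[Si](c1ccccc1)(c1ccccc1)OC[C@@]1(C)CO1 | intermediate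
3 | but-3-en-1-ylmagnesium bromide | C=CCC[Mg]Br | starting material
4 | (2R)-1-[(tert-butyldiphenylsilyl)oxy]-2-methylhept-6-en-2-ol | C=CCCC[C@@](C)(O)CO[Si](c1ccccc1)(c1ccccc1)C(C)(C)C | intermediate
5 | (6R)-7-[(tert-butyldiphenylsilyl)oxy]-6-hydroxy-6-methylheptan-2-one | CC(=O)CCC[C@@](C)(O)CO[Si](c1ccccc1)(c1ccccc1)C(C)(C)C | intermediate
6 | (6R)-6-{[(tert-butyldiphenylsilyl)oxy]methyl}-2,6-dimethyloxan-2-ol, cyclic hemiketal, both C2 epimers | CC1(O)CCC[C@](C)(CO[Si](c2ccccc2)(c2ccccc2)C(C)(C)C)O1 | intermediate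
7 | tert-butyl{[(2R)-2,6-dimethyl-3,4-dihydro-2H-pyran-2-yl]methoxy}diphenylsilane | CC1=CCC[C@](C)(CO[Si](c2ccccc2)(c2ccccc2)C(C)(C)C)O1 | intermediate
8 | N-{[(2R)-2-{[(tert-butyldiphenylsilyl)oxy]methyl}-2,6-dimethyl-3,4-dihydro-2H-pyran-5-yl]methylidene}-N-methylmethanaminium chloride | CC1=C(C=[N+](C)C)CC[C@](C)(CO[Si](c2ccccc2)(c2ccccc2)C(C)(C)C)O1.[Cl-] | intermediate
9 | (2R)-2-{[(tert-butyldiphenylsilyl)oxy]methyl}-2,6-dimethyl-3,4-dihydro-2H-pyran-5-carbaldehyde | CC1=C(C=O)CC[C@](C)(CO[Si](c2ccccc2)(c2ccccc2)C(C)(C)C)O1 | intermediate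
10 | ethyl (2-methyl-1,3-dioxolan-2-yl)acetate | CCOC(=O)CC1(C)OCCO1 | starting material
11 | N-methoxy-N-methyl-2-(2-methyl-1,3-dioxolan-2-yl)acetamide | CON(C)C(=O)CC1(C)OCCO1 | intermediate
12 | lithium [(6R)-6-{[(tert-butyldiphenylsilyl)oxy]methyl}-6-methyl-2-methylideneoxan-3-ylidene]methanolate, enolate geometry not defined | [Li+].[O-]C=C1CC[C@](C)(CO[Si](c2ccccc2)(c2ccccc2)C(C)(C)C)OC1=C | intermediate
13 | lithium 1-[(6R)-6-{[(tert-butyldiphenylsilyl)oxy]methyl}-3-formyl-6-methyl-5,6-dihydro-4H-pyran-2-yl]-2-[methoxy(methyl)amino]-3-(2-methyl-1,3-dioxolan-2-yl)propan-2-olate, carbinol centre not defined | CON(C)C([O-])(CC1=C(C=O)CC[C@](C)(CO[Si](c2ccccc2)(c2ccccc2)C(C)(C)C)O1)CC1(C)OCCO1.[Li+] | intermediate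
14 | (2R)-2-{[(tert-butyldiphenylsilyl)oxy]methyl}-2-methyl-6-[3-(2-methyl-1,3-dioxolan-2-yl)-2-oxopropyl]-3,4-dihydro-2H-pyran-5-carbaldehyde | CC1(CC(=O)CC2=C(C=O)CC[C@](C)(CO[Si](c3ccccc3)(c3ccccc3)C(C)(C)C)O2)OCCO1 | intermediate
15 | (2R)-2-{[(tert-butyldiphenylsilyl)oxy]methyl}-6-(2,4-dioxopentyl)-2-methyl-3,4-dihydro-2H-pyran-5-carbaldehyde | CC(=O)CC(=O)CC1=C(C=O)CC[C@](C)(CO[Si](c2ccccc2)(c2ccccc2)C(C)(C)C)O1 | intermediate
16 | (2R)-6-acetyl-2-{[(tert-butyldiphenylsilyl)oxy]methyl}-2-methyl-3,4-dihydro-2H-chromen-7(8H)-one | O=C1CC2=C(C=C1C(C)=O)CC[C@](C)(CO[Si](c1ccccc1)(c1ccccc1)C(C)(C)C)O2 | intermediate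
17 | 1-[(2R)-2-{[(tert-butyldiphenylsilyl)oxy]methyl}-7-hydroxy-2-methyl-3,4-dihydro-2H-chromen-6-yl]ethan-1-one | CC(=O)c1cc2CC[C@](C)(CO[Si](c3ccccc3)(c3ccccc3)C(C)(C)C)Oc2cc1O | intermediate
18 | 1-[(2R)-2-{[(tert-butyldiphenylsilyl)oxy]methyl}-7-hydroxy-2-methyl-2H-chromen-6-yl]ethan-1-one | CC(=O)c1cc2C=C[C@](C)(CO[Si](c3ccccc3)(c3ccccc3)C(C)(C)C)Oc2cc1O | intermediate
19 | 1-[(2R)-7-hydroxy-2-(hydroxymethyl)-2-methyl-2H-chromen-6-yl]ethan-1-one | CC(=O)c1cc2C=C[C@](C)(CO)Oc2cc1O | intermediate
20 | ferulic acid, (E)-3-(4-hydroxy-3-methoxyphenyl)prop-2-enoic acid | COc1cc(/C=C/C(=O)O)ccc1O | starting material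
21 | (E)-3-(4-acetoxy-3-methoxyphenyl)prop-2-enoic acid | COc1cc(/C=C/C(=O)O)ccc1OC(C)=O | intermediate
22 | [(2R)-6-acetyl-7-hydroxy-2-methyl-2H-chromen-2-yl]methyl (E)-3-(4-acetoxy-3-methoxyphenyl)prop-2-enoate | COc1cc(/C=C/C(=O)OC[C@@]2(C)C=Cc3cc(C(C)=O)c(O)cc3O2)ccc1OC(C)=O | intermediate
23 | [(2R)-6-acetyl-7-hydroxy-2-methyl-2H-chromen-2-yl]methyl (E)-3-(4-hydroxy-3-methoxyphenyl)prop-2-enoate | COc1cc(/C=C/C(=O)OC[C@@]2(C)C=Cc3cc(C(C)=O)c(O)cc3O2)ccc1O | target

**Step count**
Total: 14 steps. Longest linear sequence: 12 steps (steps 1–5, 7–11, 13 and 14); steps 6 and 12 prepare the two side fragments.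

**Steps most likely to fail**

1. Step 9 (ring closure and aromatisation). The amine may exchange at C8a and open the pyran, reversible O-cyclisation may hold the material as pyranols, the acetyl group may be lost by retro-Claisen cleavage, or intermolecular condensation may outrun ring closure. The fallback uses known chemistry, brings the arene in intact and closes the pyran ring onto it. It sets out from epoxide 2. CuI-catalysed opening with (2-bromo-4-methoxybenzyl)magnesium chloride should give the tertiary alcohol (2R)-4-(2-bromo-4-methoxyphenyl)-1-[(tert-butyldiphenylsilyl)oxy]-2-methylbutan-2-ol F1. Intramolecular palladium-catalysed C–O coupling (Pd(OAc)2, 2-(di-tert-butylphosphino)-1,1'-binaphthyl, Cs2CO3, toluene, 80 °C) should close the chroman tert-butyl{[(2R)-7-methoxy-2-methyl-3,4-dihydro-2H-chromen-2-yl]methoxy}diphenylsilane F2. Friedel–Crafts acetylation (AcCl, SnCl4, CH2Cl2, −20 °C) at C6, para to the ring oxygen, should give 1-[(2R)-2-{[(tert-butyldiphenylsilyl)oxy]methyl}-7-methoxy-2-methyl-3,4-dihydro-2H-chromen-6-yl]ethan-1-one F3. Chelation-directed demethylation with BCl3 (CH2Cl2, −78 °C) then rejoins the route at chroman 17.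

2. Step 7 (dienolate acylation). The lithium amide may attack the formyl group, the dienolate may condense with unreacted aldehyde, acylation may occur on oxygen, or the Weinreb amide may react too slowly. The fallback replaces the base-mediated acylation by a Lewis-acid aldol addition and an oxidation, and sets out from aldehyde 9. Soft enolisation (TBSOTf, Et3N, CH2Cl2, 0 °C) should give the silyl dienol ether tert-butyl{[(2R)-5-{[(tert-butyldimethylsilyl)oxy]methylidene}-2-methyl-6-methylideneoxan-2-yl]methoxy}diphenylsilane F4. The partner 2-(2-methyl-1,3-dioxolan-2-yl)acetaldehyde F5 is made from ester 10 with i-Bu2AlH (CH2Cl2, −78 °C). A BF3·OEt2-promoted vinylogous Mukaiyama aldol addition at the terminal methylene of the diene should give (2R)-2-{[(tert-butyldiphenylsilyl)oxy]methyl}-6-[2-hydroxy-3-(2-methyl-1,3-dioxolan-2-yl)propyl]-2-methyl-3,4-dihydro-2H-pyran-5-carbaldehyde F6. Dess–Martin oxidation of the secondary alcohol comes back to keto ketal 14.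

3. Step 5 (formylation). A second formylation may occur at the C6 methyl through the conjugated iminium salt, the enol ether may be opened by the hydrogen chloride released, or the reagent may attack the silyl ether. The fallback introduces the carbon at the acid oxidation level and adjusts it afterwards, setting out from enol ether 7. Acylation at C5 with trichloroacetyl chloride and pyridine (CH2Cl2, 0 °C) should give 2,2,2-trichloro-1-[(2R)-2-{[(tert-butyldiphenylsilyl)oxy]methyl}-2,6-dimethyl-3,4-dihydro-2H-pyran-5-yl]ethan-1-one F7. Haloform-type cleavage with NaOMe in MeOH should give methyl (2R)-2-{[(tert-butyldiphenylsilyl)oxy]methyl}-2,6-dimethyl-3,4-dihydro-2H-pyran-5-carboxylate F8. Reduction with i-Bu2AlH (CH2Cl2, −78 °C) should give [(2R)-2-{[(tert-butyldiphenylsilyl)oxy]methyl}-2,6-dimethyl-3,4-dihydro-2H-pyran-5-yl]methanol F9. Oxidation with MnO2 returns to aldehyde 9.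

**Further compounds**
F1 | step 9 | (2R)-4-(2-bromo-4-methoxyphenyl)-1-[(tert-butyldiphenylsilyl)oxy]-2-methylbutan-2-ol | COc1ccc(CC[C@@](C)(O)CO[Si](c2ccccc2)(c2ccccc2)C(C)(C)C)c(Br)c1
F2 | step 9 | tert-butyl{[(2R)-7-methoxy-2-methyl-3,4-dihydro-2H-chromen-2-yl]methoxy}diphenylsilane | COc1ccc2CC[C@](C)(CO[Si](c3ccccc3)(c3ccccc3)C(C)(C)C)Oc2c1
F3 | step 9 | 1-[(2R)-2-{[(tert-butyldiphenylsilyl)oxy]methyl}-7-methoxy-2-methyl-3,4-dihydro-2H-chromen-6-yl]ethan-1-one | CC(=O)c1cc2CC[C@](C)(CO[Si](c3ccccc3)(c3ccccc3)C(C)(C)C)Oc2cc1OC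
F4 | step 7 | tert-butyl{[(2R)-5-{[(tert-butyldimethylsilyl)oxy]methylidene}-2-methyl-6-methylideneoxan-2-yl]methoxy}diphenylsilane, enol ether geometry not defined | C=C1C(=CO[Si](C)(C)C(C)(C)C)CC[C@](C)(CO[Si](c2ccccc2)(c2ccccc2)C(C)(C)C)O1
F5 | step 7 | 2-(2-methyl-1,3-dioxolan-2-yl)acetaldehyde | CC1(CC=O)OCCO1
F6 | step 7 | (2R)-2-{[(tert-butyldiphenylsilyl)oxy]methyl}-6-[2-hydroxy-3-(2-methyl-1,3-dioxolan-2-yl)propyl]-2-methyl-3,4-dihydro-2H-pyran-5-carbaldehyde, both carbinol epimers | CC1(CC(O)CC2=C(C=O)CC[C@](C)(CO[Si](c3ccccc3)(c3ccccc3)C(C)(C)C)O2)OCCO1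
F7 | step 5 | 2,2,2-trichloro-1-[(2R)-2-{[(tert-butyldiphenylsilyl)oxy]methyl}-2,6-dimethyl-3,4-dihydro-2H-pyran-5-yl]ethan-1-one | CC1=C(C(=O)C(Cl)(Cl)Cl)CC[C@](C)(CO[Si](c2ccccc2)(c2ccccc2)C(C)(C)C)O1
F8 | step 5 | methyl (2R)-2-{[(tert-butyldiphenylsilyl)oxy]methyl}-2,6-dimethyl-3,4-dihydro-2H-pyran-5-carboxylate | CC1=C(C(=O)OC)CC[C@](C)(CO[Si](c2ccccc2)(c2ccccc2)C(C)(C)C)O1
F9 | step 5 | [(2R)-2-{[(tert-butyldiphenylsilyl)oxy]methyl}-2,6-dimethyl-3,4-dihydro-2H-pyran-5-yl]methanol | CC1=C(CO)CC[C@](C)(CO[Si](c2ccccc2)(c2ccccc2)C(C)(C)C)O1
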